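Assumption: 5-hydroxyvanillin, (2R,4R)-1,5-dichloropentane-2,4-diol and 4-(benzyloxy)-3-methoxybenzyl alcohol are taken as catalogue compounds.

**Retrosynthetic overview**
- The target comes from its tris(benzyl ether) by one final hydrogenolysis.
- The oxane ring is the only ring formed and is closed last, by reductive etherification of an open-chain (3R,5S)-3,5-dihydroxy aryl ketone; this sets C2 cis to C6.
- The aryl ketone is unmasked from a 2-aryl-1,3-dithiane diol.
- Key bond C1–C2: the lithiated 2-aryl-1,3-dithiane (an aroyl anion equivalent) opens one oxirane of (R,R)-1,2:4,5-diepoxypentane at its CH2. The second oxirane is opened in the same flask by a benzyl Grignard (C6–C7), so both carbinol stereocentres come from the bis-epoxide.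
- Building blocks: 5-hydroxyvanillin, (2R,4R)-1,5-dichloropentane-2,4-diol, 4-(benzyloxy)-3-methoxybenzyl alcohol.

**Route**

Step 1
Reactants: 1 5-hydroxyvanillin (3,4-dihydroxy-5-methoxybenzaldehyde)
Product: 2 3,4-bis(benzyloxy)-5-methoxybenzaldehyde
Conditions: BnBr (2.3 equiv), K2CO3 (3 equiv), DMF, 60 °C
Reagents that add atoms: benzyl bromide BrCc1ccccc1
Why: Williamson ether synthesis; both phenoxides are benzylated by SN2 and the aldehyde is untouched (no stereocentre).

Step 2
Reactants: 2 3,4-bis(benzyloxy)-5-methoxybenzaldehyde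
Product: 3 2-[3,4-bis(benzyloxy)-5-methoxyphenyl]-1,3-dithiane
Conditions: propane-1,3-dithiol (1.1 equiv), BF3·OEt2 (20 mol %), CH2Cl2, 0 °C → rt
Reagents that add atoms: propane-1,3-dithiol SCCCS
Why: Lewis-acid-catalysed dithioacetalisation gives the Corey–Seebach dithiane, whose benzylic C2–H between two sulfurs is readily lithiated; aryl benzyl ethers tolerate catalytic BF3 at this temperature.

Step 3
Reactants: 4 (2R,4R)-1,5-dichloropentane-2,4-diol
Product: 5 (2R,2'R)-2,2'-methylenebis(oxirane) [(R,R)-1,2:4,5-diepoxypentane]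
Conditions: powdered KOH (4 equiv), Et2O, rt; filter, distil carefully
Reagents that add atoms: none
Why: Double intramolecular Williamson (chlorohydrin-to-epoxide) closure; each alkoxide displaces a primary chloride, no bond at a stereocentre is broken, so (R,R) is retained.

Step 4
Reactants: 6 4-(benzyloxy)-3-methoxybenzyl alcohol
Product: 7 4-(benzyloxy)-3-methoxybenzyl chloride
Conditions: SOCl2 (1.2 equiv), cat. DMF, CH2Cl2, 0 °C; used crude at once
Reagents that add atoms: thionyl chloride ClS(Cl)=O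
Why: Chlorodehydroxylation of an activated benzylic alcohol through its chlorosulfite (SN2/SNi).

Step 5
Reactants: 3 2-[3,4-bis(benzyloxy)-5-methoxyphenyl]-1,3-dithiane; 5 (2R,2'R)-2,2'-methylenebis(oxirane); 7 4-(benzyloxy)-3-methoxybenzyl chloride
Product: 11 (2R,4S)-1-{2-[3,4-bis(benzyloxy)-5-methoxyphenyl]-1,3-dithian-2-yl}-6-[4-(benzyloxy)-3-methoxyphenyl]hexane-2,4-diol, via 2-lithio-1,3-dithiane 8 (not isolated), via benzylic Grignard reagent 9 (not isolated), via lithium epoxy alkoxide 10 (not isolated)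
Conditions: 3, n-BuLi (1.05 equiv), THF, −78 → −25 °C; cannulate into 5 (1.5 equiv), THF, −78 → −25 °C; then CuI (15 mol %) and 9 (3.5 equiv, from 7 + Mg, THF, 0 °C, slow addition), −40 → 0 °C; aq NH4Cl
Reagents that add atoms: none
Why: Corey–Seebach acyl-anion alkylation followed by copper-catalysed Grignard epoxide opening. The lithiated dithiane (masked aroyl anion) attacks the CH2 of one of the two homotopic oxiranes of C2-symmetric 5 by SN2; alkoxide 10 keeps the second oxirane (4-exo/5-endo closure is disfavoured) until Grignard 9 opens it at CH2; no C–O bond at a carbinol carbon is broken, so the (2R,4S) anti-diol is inherited entirely from 5.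

Step 6
Reactants: 11 (2R,4S)-1-{2-[3,4-bis(benzyloxy)-5-methoxyphenyl]-1,3-dithian-2-yl}-6-[4-(benzyloxy)-3-methoxyphenyl]hexane-2,4-diol
Product: 12 (3R,5S)-1-[3,4-bis(benzyloxy)-5-methoxyphenyl]-7-[4-(benzyloxy)-3-methoxyphenyl]-3,5-dihydroxyheptan-1-one
Conditions: MeI (10 equiv), CaCO3 (5 equiv), MeCN/H2O (9:1), 45 °C
Reagents that add atoms: water O
Why: Alkylative dithiane hydrolysis; S-methylation turns sulfur into a leaving group and the aryl-stabilised thionium ion is hydrolysed under CaCO3-buffered neutral conditions that spare the β-hydroxy ketone and the benzyl ethers; the two stereocentres are not involved.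

Step 7
Reactants: 12 (3R,5S)-1-[3,4-bis(benzyloxy)-5-methoxyphenyl]-7-[4-(benzyloxy)-3-methoxyphenyl]-3,5-dihydroxyheptan-1-one
Product: 15 (2S,4R,6S)-2-[3,4-bis(benzyloxy)-5-methoxyphenyl]-6-{2-[4-(benzyloxy)-3-methoxyphenyl]ethyl}oxan-4-ol, via cyclic hemiketal 13 (not isolated), via oxocarbenium triflate 14 (not isolated)
Conditions: Et3SiH (4 equiv), TMSOTf (0.3 equiv), CH2Cl2, −78 → −40 °C; aq NaHCO3
Reagents that add atoms: none
Why: Reductive etherification (silane reduction of a cyclic oxocarbenium ion). The C5 hydroxyl closes onto the aryl ketone to hemiketal 13 and TMSOTf ionises it to the aryl-stabilised oxocarbenium 14; Et3SiH then delivers hydride axially to the half-chair that keeps the C4 hydroxyl and the C6 side chain equatorial, which places the aryl group equatorial and sets C2 as S (2,4,6-all-cis, also the thermodynamic isomer).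

Step 8
Reactants: 15 (2S,4R,6S)-2-[3,4-bis(benzyloxy)-5-methoxyphenyl]-6-{2-[4-(benzyloxy)-3-methoxyphenyl]ethyl}oxan-4-ol
Product: 16 (2S,4R,6S)-2-(3,4-dihydroxy-5-methoxyphenyl)-6-[2-(4-hydroxy-3-methoxyphenyl)ethyl]oxan-4-ol
Conditions: H2 (1 atm), 10% Pd/C, degassed EtOAc/MeOH (4:1), rt; stop after 3 equiv H2; filter under Ar
Reagents that add atoms: none
Why: Catalytic hydrogenolysis; the three aryl O–CH2Ph bonds cleave much faster than the ring's benzylic dialkyl ether in neutral solvent, and no stereocentre is touched.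

**Compound list**
1 | 5-hydroxyvanillin (3,4-dihydroxy-5-methoxybenzaldehyde) | COc1cc(C=O)cc(O)c1O | starting material
2 | 3,4-bis(benzyloxy)-5-methoxybenzaldehyde | COc1cc(C=O)cc(OCc2ccccc2)c1OCc1ccccc1 | intermediate
3 | 2-[3,4-bis(benzyloxy)-5-methoxyphenyl]-1,3-dithiane | COc1cc(C2SCCCS2)cc(OCc2ccccc2)c1OCc1ccccc1 | intermediate
4 | (2R,4R)-1,5-dichloropentane-2,4-diol | ClC[C@H](O)C[C@@H](O)CCl | starting material
5 | (2R,2'R)-2,2'-methylenebis(oxirane) [(R,R)-1,2:4,5-diepoxypentane] | C1O[C@@H]1C[C@@H]1CO1 | intermediate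
6 | 4-(benzyloxy)-3-methoxybenzyl alcohol | COc1cc(CO)ccc1OCc1ccccc1 | starting material
7 | 4-(benzyloxy)-3-methoxybenzyl chloride | COc1cc(CCl)ccc1OCc1ccccc1 | intermediate
8 | 2-lithio-2-[3,4-bis(benzyloxy)-5-methoxyphenyl]-1,3-dithiane (formed in the flask) | COc1cc(C2([Li])SCCCS2)cc(OCc2ccccc2)c1OCc1ccccc1 | intermediate
9 | [4-(benzyloxy)-3-methoxybenzyl]magnesium chloride (formed in the flask) | COc1cc(C[Mg]Cl)ccc1OCc1ccccc1 | intermediate
10 | lithium (2R)-1-{2-[3,4-bis(benzyloxy)-5-methoxyphenyl]-1,3-dithian-2-yl}-3-[(2R)-oxiran-2-yl]propan-2-olate (formed in the flask) | COc1cc(C2(C[C@H](O[Li])C[C@@H]3CO3)SCCCS2)cc(OCc2ccccc2)c1OCc1ccccc1 | intermediate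
11 | (2R,4S)-1-{2-[3,4-bis(benzyloxy)-5-methoxyphenyl]-1,3-dithian-2-yl}-6-[4-(benzyloxy)-3-methoxyphenyl]hexane-2,4-diol | COc1cc(C2(C[C@H](O)C[C@@H](O)CCc3ccc(OCc4ccccc4)c(OC)c3)SCCCS2)cc(OCc2ccccc2)c1OCc1ccccc1 | intermediate
12 | (3R,5S)-1-[3,4-bis(benzyloxy)-5-methoxyphenyl]-7-[4-(benzyloxy)-3-methoxyphenyl]-3,5-dihydroxyheptan-1-one | COc1cc(C(=O)C[C@H](O)C[C@@H](O)CCc2ccc(OCc3ccccc3)c(OC)c2)cc(OCc2ccccc2)c1OCc1ccccc1 | intermediate
13 | (4R,6S)-2-[3,4-bis(benzyloxy)-5-methoxyphenyl]-6-{2-[4-(benzyloxy)-3-methoxyphenyl]ethyl}oxane-2,4-diol (cyclic hemiketal of 12, either C2 epimer; formed in the flask) | COc1cc(C2(O)C[C@H](O)C[C@H](CCc3ccc(OCc4ccccc4)c(OC)c3)O2)cc(OCc2ccccc2)c1OCc1ccccc1 | intermediate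
14 | cyclic 2-aryl oxocarbenium triflate from loss of the anomeric hydroxyl of 13 (C4 hydroxyl and C6 side chain cis as in 13; formed in the flask) | COc1cc(C2=[O+][C@@H](CCc3ccc(OCc4ccccc4)c(OC)c3)C[C@@H](O)C2)cc(OCc2ccccc2)c1OCc1ccccc1.[O-]S(=O)(=O)C(F)(F)F | intermediate
15 | (2S,4R,6S)-2-[3,4-bis(benzyloxy)-5-methoxyphenyl]-6-{2-[4-(benzyloxy)-3-methoxyphenyl]ethyl}oxan-4-ol | COc1cc(CC[C@H]2C[C@@H](O)C[C@@H](c3cc(OCc4ccccc4)c(OCc4ccccc4)c(OC)c3)O2)ccc1OCc1ccccc1 | intermediate
16 | (2S,4R,6S)-2-(3,4-dihydroxy-5-methoxyphenyl)-6-[2-(4-hydroxy-3-methoxyphenyl)ethyl]oxan-4-ol (CNP0399218.1) | COc1cc(CC[C@H]2C[C@@H](O)C[C@@H](c3cc(O)c(O)c(OC)c3)O2)ccc1O | target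

**Step count**
Total steps: 8. Longest linear sequence: 6 (steps 1, 2, 5, 6, 7, 8 from 5-hydroxyvanillin); steps 3 and 4 are one-step side branches.

**Three steps most likely to fail**

Step 5. The risks are double opening of 5 by 8, Wurtz coupling and uncertain titre of the electron-rich benzylic Grignard 9, and three reactive species in one flask. The fallback sets out from 5 and makes the two bonds in separate, purified operations in the reverse order. Grignard 9 (1 equiv) with CuI (10 mol %) is added to an excess of 5 (3 equiv, the surplus recovered by distillation) at −40 °C to give the epoxy alcohol (2S)-4-[4-(benzyloxy)-3-methoxyphenyl]-1-[(2R)-oxiran-2-yl]butan-2-ol F1. F1 is then opened at its oxirane CH2 by 2.2 equiv of lithiated dithiane 8 in THF (−78 → 0 °C; the first equivalent is spent on the hydroxyl and comes back as 3). The fallback returns to the route at 11.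

Step 7. The risks are dehydration of the β-hydroxy ketone, over-reduction of the electron-rich benzylic ether to the ring-opened chain, and partial O-silylation. The fallback sets out from 12 and closes the ring by C–O bond formation at a benzylic cation, not by hydride delivery. NaBH4 in MeOH at 0 °C gives (3R,5S)-1-[3,4-bis(benzyloxy)-5-methoxyphenyl]-7-[4-(benzyloxy)-3-methoxyphenyl]heptane-1,3,5-triol F2 as a mixture of C1 epimers, which does not matter. Catalytic TsOH·H2O in CH2Cl2 at rt then ionises only the para-alkoxybenzylic carbinol; the C5 hydroxyl captures the cation in a reversible SN1 cycloetherification (the C3 hydroxyl could only give an oxetane), and both epimers funnel to the all-equatorial oxane. The fallback returns at 15.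

Step 8. The risks are hydrogenolysis of the ring's benzylic C2–O bond and air oxidation of the free catechol. The fallback sets out from 12 and removes the benzyl groups before any benzylic ether exists. H2 with 10% Pd/C in EtOAc gives (3R,5S)-1-(3,4-dihydroxy-5-methoxyphenyl)-3,5-dihydroxy-7-(4-hydroxy-3-methoxyphenyl)heptan-1-one F3. F3 is then cyclised by the same reductive etherification (Et3SiH, excess TMSOTf, MeCN/CH2Cl2, −40 °C; the phenols are silylated transiently and freed on aqueous work-up). The fallback returns at the target 16.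

**Further compounds**
F1 | step 5 | (2S)-4-[4-(benzyloxy)-3-methoxyphenyl]-1-[(2R)-oxiran-2-yl]butan-2-ol | COc1cc(CC[C@H](O)C[C@@H]2CO2)ccc1OCc1ccccc1
F2 | step 7 | (3R,5S)-1-[3,4-bis(benzyloxy)-5-methoxyphenyl]-7-[4-(benzyloxy)-3-methoxyphenyl]heptane-1,3,5-triol (both C1 epimers) | COc1cc(C(O)C[C@H](O)C[C@@H](O)CCc2ccc(OCc3ccccc3)c(OC)c2)cc(OCc2ccccc2)c1OCc1ccccc1
F3 | step 8 | (3R,5S)-1-(3,4-dihydroxy-5-methoxyphenyl)-3,5-dihydroxy-7-(4-hydroxy-3-methoxyphenyl)heptan-1-one | COc1cc(C(=O)C[C@H](O)C[C@@H](O)CCc2ccc(O)c(OC)c2)cc(O)c1O
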